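## Retrosynthetic overview

1. Mycaperoxide H ⇐ its methyl ester; the C8 methyl stereocentre ⇐ face-selective diimide reduction of an 8(17)-exocyclic alkene.
2. The 9-methyl-Δ1(10) bicycle ⇐ biomimetic 1,2-shift of the angular methyl (C10→C9), triggered at an 8α,9α-epoxy-labdane and run with the 1,2-dioxane already in place.
3. The 1,2-dioxane ⇐ biomimetic 6-exo peroxy-Michael addition of a tertiary C6 hydroperoxide (O2 captured by a radical made by cobalt-hydride hydrogen-atom transfer) onto an (E)-2-methyl-2-enoate.
4. The dienoate ⇐ cross-metathesis with methyl methacrylate and Wittig olefination of a C18 Δ8(9) methyl ketone ⇐ sclareol.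
5. Ring order: rings A and B come intact from sclareol (nature's polyene cyclization), then the dioxane ring is closed, then the skeleton is rearranged and C8 adjusted.

Assumption: bicycle positions are quoted in labdane numbering (C4 gem-dimethyl carbon, C5 ring-fusion CH, C8/C9 in ring B, C10 second ring-fusion carbon, α = face of H-5); the side chain uses the numbering of the target acid (C1 carboxyl, C6 peroxide-bearing quaternary carbon); 7 and 10 are catalogue reagents.

## Route

Step 1
Reactants: 1 (−)-sclareol
Product: 4 hydroxy ketone (8α-hydroxy-14,15-dinorlabdan-13-one), via tetraol 2 (not isolated), via hydroxy aldehyde 3 (not isolated)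
Conditions: OsO4 (2 mol%), NaIO4 (4 equiv), THF–H2O 3:1, rt
Reagents that add atoms: none
Why: Lemieux–Johnson oxidation, in which dihydroxylation of the vinyl group, periodate glycol cleavage and a second periodate cleavage of the tertiary α-hydroxy aldehyde excise C15 and C14 and leave C13 as a methyl ketone, with no stereocentre of the bicycle touched.

Step 2
Reactants: 4 hydroxy ketone
Product: 6 unsaturated ketone (14,15-dinorlabd-8-en-13-one), via sclareol oxide 5 (not isolated)
Conditions: p-TsOH·H2O (10 mol%), toluene, reflux, Dean–Stark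
Reagents that add atoms: none
Why: acid-catalysed E1 dehydration under thermodynamic control, in which the cyclic enol ether formed first re-ionises at C8 and drains to the tetrasubstituted Δ8(9) alkene with release of the ketone; C5 and C10 are untouched and no new stereocentre forms.

Step 3
Reactants: 6 unsaturated ketone; 7 (but-3-en-1-yl)triphenylphosphonium bromide
Product: 9 skipped triene (3E/3Z mixture), via ylide 8 (not isolated)
Conditions: 7, NaN(SiMe3)2, THF, 0 °C; then 6, 0 → 60 °C
Reagents that add atoms: 7 (but-3-en-1-yl)triphenylphosphonium bromide, C=CCC[P+](c1ccccc1)(c1ccccc1)c1ccccc1.[Br-]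
Why: Wittig olefination of the unhindered methyl ketone by a non-stabilised ylide; the E/Z ratio of the new trisubstituted alkene does not matter because its substituted carbon (later C6) becomes a radical centre in step 5.

Step 4
Reactants: 9 skipped triene; 10 methyl methacrylate
Product: 11 dienoate, methyl (2E)-2,6-dimethyl-8-(bicyclyl)octa-2,5-dienoate (5E/5Z mixture)
Conditions: 10 (10 equiv), second-generation Grubbs catalyst RuCl2(=CHPh)(PCy3)(H2IMes) (5 mol%), CH2Cl2, 40 °C
Reagents that add atoms: 10 methyl methacrylate, C=C(C)C(=O)OC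
Why: olefin cross-metathesis of the only monosubstituted alkene with methyl methacrylate gives the (E)-2-methyl-2-enoate (thermodynamic E selectivity), while the tri- and tetrasubstituted alkenes do not engage the ruthenium carbene.

Step 5
Reactants: 11 dienoate
Product: 14 dioxane ester, methyl (2S)-2-[(3S,6R)-6-methyl-6-{2-(bicyclyl)ethyl}-1,2-dioxan-3-yl]propanoate, via silyl peroxide 12 (not isolated), via hydroperoxide 13 (not isolated)
Conditions: Co(thd)2 (10 mol%; thd = 2,2,6,6-tetramethylheptane-3,5-dionate), O2 (1 atm), Et3SiH, ClCH2CH2Cl, rt; then K2CO3 (0.3 equiv), MeOH, 0 °C → rt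
Reagents that add atoms: dioxygen, O=O
Why: Mukaiyama–Isayama hydroperoxysilylation (hydrogen-atom transfer from a cobalt hydride to C5 of the electron-rich trisubstituted alkene and O2 capture by the tertiary C6 radical, sparing the tetrasubstituted ring alkene and the electron-poor enoate) followed by methanolysis of the O–Si bond and base-mediated 6-exo-trig peroxy-Michael (oxa-Michael) addition, the ring closure of the presumed biosynthesis; C6 forms without facial bias (about 1:1), C3 and C2 are set in the reversible conjugate addition and enolate protonation through a chair with the propanoate equatorial, and the (2S,3S,6R) isomer 14 is isolated by chromatography (HPLC) as a minor share of the stereoisomer mixture, its C2/C3 isomers of the same C6 series being re-equilibrated under the same base.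

Step 6
Reactants: 14 dioxane ester
Product: 15 8α,9α-epoxide of 14
Conditions: mCPBA, CH2Cl2, 0 °C
Reagents that add atoms: mCPBA, O=C(OO)c1cccc(Cl)c1
Why: Prilezhaev epoxidation of the only remaining alkene; the peracid attacks the α face, opposite the axial C10 methyl group, which fixes the 8α,9α-epoxide, and the dialkyl peroxide and ester are inert.

Step 7
Reactants: 15 epoxide
Product: 16 rearranged tertiary alcohol (8α-hydroxy, 8β-methyl, 9β-methyl, 9α-side chain, Δ1(10))
Conditions: BF3·OEt2 (0.2 equiv), CH2Cl2, −78 °C, 10 min; Et3N quench at −78 °C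
Reagents that add atoms: none
Why: Lewis-acid epoxide opening at C9 with concerted anti-periplanar Wagner–Meerwein shift of the angular methyl from C10 to the β face of C9 (the laboratory counterpart of the biosynthetic backbone rearrangement) sets the quaternary C9 stereospecifically (methyl β, side chain α) and keeps the C8–O bond, and kinetic loss of H-1 from the C10 cation (the CH2 proton rather than the shielded tertiary H-5 next to the gem-dimethyl carbon, as in α- over β-cyclogeranyl formation) gives the Δ1(10) alkene; catalytic acid, −78 °C and a cold amine quench are chosen to prevent drift to the tetrasubstituted alkene and to spare the peroxide.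

Step 8
Reactants: 16 rearranged tertiary alcohol
Product: 17 exocyclic alkene (8(17)-ene)
Conditions: SOCl2, pyridine, CH2Cl2, −40 °C
Reagents that add atoms: none
Why: dehydration by activation of the tertiary hydroxyl with SOCl2 and pyridine-mediated E2 elimination; the equatorial C8–O bond has no anti-periplanar ring hydrogen (C9 is quaternary), so a methyl hydrogen is removed and only the exocyclic alkene forms, and the C8 centre is erased on purpose to be reset in step 9.

Step 9
Reactants: 17 exocyclic alkene
Product: 18 mycaperoxide H methyl ester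
Conditions: 2-nitrobenzenesulfonohydrazide (NBSH), Et3N, CH2Cl2, rt
Reagents that add atoms: none
Why: diimide reduction (concerted syn transfer of H2) touches only the 1,1-disubstituted alkene and leaves the hindered trisubstituted alkene, the O–O bond and the ester; hydrogen reaches C8 from the axial β face, anti to the axial C9 side chain, so H-8 is β and the new methyl group equatorial (R at that carbon).

Step 10
Reactants: 18 mycaperoxide H methyl ester
Product: 19 mycaperoxide H
Conditions: LiOH, THF–H2O, 0 °C → rt; then 1 M HCl to pH 3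
Reagents that add atoms: lithium hydroxide, [Li+].[OH-]
Why: saponification (BAc2) of the unhindered methyl ester at low temperature; the dialkyl peroxide survives hydroxide and C2 is not epimerised under these mild conditions.

## Compound list

1 | (−)-sclareol, (13R)-labd-14-ene-8α,13-diol | C[C@]12CCCC(C)(C)[C@@H]1CC[C@@](C)(O)[C@@H]2CC[C@@](C)(O)C=C | starting material
2 | (13R)-labdane-8α,13,14,15-tetraol (both C14 epimers) | C[C@]12CCCC(C)(C)[C@@H]1CC[C@@](C)(O)[C@@H]2CC[C@@](C)(O)C(O)CO | intermediate
3 | (13R)-8α,13-dihydroxy-15-norlabdan-14-al | C[C@]12CCCC(C)(C)[C@@H]1CC[C@@](C)(O)[C@@H]2CC[C@@](C)(O)C=O | intermediate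
4 | 8α-hydroxy-14,15-dinorlabdan-13-one | C[C@]12CCCC(C)(C)[C@@H]1CC[C@@](C)(O)[C@@H]2CCC(C)=O | intermediate
5 | sclareol oxide (8α,13-epoxy-14,15-dinorlabd-12-ene) | C[C@]12CCCC(C)(C)[C@@H]1CC[C@@]3(C)OC(C)=CC[C@H]23 | intermediate
6 | 14,15-dinorlabd-8-en-13-one | C[C@]12CCCC(C)(C)[C@@H]1CCC(C)=C2CCC(C)=O | intermediate
7 | (but-3-en-1-yl)triphenylphosphonium bromide | C=CCC[P+](c1ccccc1)(c1ccccc1)c1ccccc1.[Br-] | starting material
8 | (but-3-en-1-ylidene)triphenylphosphorane | C=CCC=P(c1ccccc1)(c1ccccc1)c1ccccc1 | intermediate
9 | (4aS,8aS)-2,5,5,8a-tetramethyl-1-(3-methylhepta-3,6-dien-1-yl)-3,4,4a,5,6,7,8,8a-octahydronaphthalene (3E/3Z mixture) | C[C@]12CCCC(C)(C)[C@@H]1CCC(C)=C2CCC(C)=CCC=C | intermediate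
10 | methyl methacrylate | C=C(C)C(=O)OC | starting material
11 | methyl (2E)-2,6-dimethyl-8-[(4aS,8aS)-2,5,5,8a-tetramethyl-3,4,4a,5,6,7,8,8a-octahydronaphthalen-1-yl]octa-2,5-dienoate (5E/5Z mixture) | C[C@]12CCCC(C)(C)[C@@H]1CCC(C)=C2CCC(C)=CC/C=C(\C)C(=O)OC | intermediate
12 | methyl (2E,6S)-2,6-dimethyl-8-[(4aS,8aS)-2,5,5,8a-tetramethyl-3,4,4a,5,6,7,8,8a-octahydronaphthalen-1-yl]-6-[(triethylsilyl)peroxy]oct-2-enoate (formed together with its 6R epimer; the epimer drawn leads to the target) | C[C@]12CCCC(C)(C)[C@@H]1CCC(C)=C2CC[C@@](C)(OO[Si](CC)(CC)CC)CC/C=C(\C)C(=O)OC | intermediate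
13 | methyl (2E,6S)-6-hydroperoxy-2,6-dimethyl-8-[(4aS,8aS)-2,5,5,8a-tetramethyl-3,4,4a,5,6,7,8,8a-octahydronaphthalen-1-yl]oct-2-enoate (formed together with its 6R epimer; same C6 geometry as 6R of the ring in 14) | C[C@]12CCCC(C)(C)[C@@H]1CCC(C)=C2CC[C@@](C)(OO)CC/C=C(\C)C(=O)OC | intermediate
14 | methyl (2S)-2-[(3S,6R)-6-methyl-6-{2-[(4aS,8aS)-2,5,5,8a-tetramethyl-3,4,4a,5,6,7,8,8a-octahydronaphthalen-1-yl]ethyl}-1,2-dioxan-3-yl]propanoate | C[C@H](C(=O)OC)[C@@H]1CC[C@@](C)(CCC2=C(C)CC[C@H]3C(C)(C)CCC[C@]23C)OO1 | intermediate
15 | 8α,9α-epoxide of 14 (oxirane across C8–C9 on the face opposite the angular methyl; side-chain stereocentres unchanged) | C[C@H](C(=O)OC)[C@@H]1CC[C@@](C)(CC[C@@]23O[C@]2(C)CC[C@H]4C(C)(C)CCC[C@]34C)OO1 | intermediate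
16 | methyl (2S)-2-[(3S,6R)-6-{2-[(1S,2R,4aS)-2-hydroxy-1,2,5,5-tetramethyl-1,2,3,4,4a,5,6,7-octahydronaphthalen-1-yl]ethyl}-6-methyl-1,2-dioxan-3-yl]propanoate | C[C@H](C(=O)OC)[C@@H]1CC[C@@](C)(CC[C@@]2(C)C3=CCCC(C)(C)[C@@H]3CC[C@@]2(C)O)OO1 | intermediate
17 | methyl (2S)-2-[(3S,6R)-6-methyl-6-{2-[(1R,4aS)-1,5,5-trimethyl-2-methylidene-1,2,3,4,4a,5,6,7-octahydronaphthalen-1-yl]ethyl}-1,2-dioxan-3-yl]propanoate | C[C@H](C(=O)OC)[C@@H]1CC[C@@](C)(CC[C@@]2(C)C3=CCCC(C)(C)[C@@H]3CCC2=C)OO1 | intermediate
18 | mycaperoxide H methyl ester, methyl (2S)-2-[(3S,6R)-6-methyl-6-{2-[(1R,2R,4aS)-1,2,5,5-tetramethyl-1,2,3,4,4a,5,6,7-octahydronaphthalen-1-yl]ethyl}-1,2-dioxan-3-yl]propanoate | C[C@H](C(=O)OC)[C@@H]1CC[C@@](C)(CC[C@@]2(C)C3=CCCC(C)(C)[C@@H]3CC[C@H]2C)OO1 | intermediate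
19 | mycaperoxide H, (2S)-2-[(3S,6R)-6-methyl-6-{2-[(1R,2R,4aS)-1,2,5,5-tetramethyl-1,2,3,4,4a,5,6,7-octahydronaphthalen-1-yl]ethyl}-1,2-dioxan-3-yl]propanoic acid | C[C@H](C(=O)O)[C@@H]1CC[C@@](C)(CC[C@@]2(C)C3=CCCC(C)(C)[C@@H]3CC[C@H]2C)OO1 | target

## Step count and risks

Total steps: 10. Longest linear sequence: 10 (from 1; 7 and 10 are purchased).

The three steps most likely to fail are steps 7, 5 and 8.

**Step 7.** The activated epoxide can instead undergo semipinacol ring contraction, the C10 cation can lose H-5 to give the tetrasubstituted Δ5(10) alkene, and BF3 may damage the dioxane. The fallback replaces the epoxide trigger by a bromonium ion; it sets out from 14 and comes back at 17. Compound 14 is treated with 2,4,4,6-tetrabromocyclohexa-2,5-dienone in MeNO2 at −20 °C over NaHCO3. The α-bromonium ion opens at C9 with the same anti-periplanar methyl shift, and the tribromophenoxide removes H-1, giving the tertiary 8α-bromide F1 with no Lewis acid near the peroxide. DBU in toluene then removes a methyl hydrogen (the only hydrogens anti to the equatorial C–Br bond) and delivers 17, so 15 and 16 are bypassed.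

**Step 5.** Nothing controls the face of O2 capture at C6, and C3/C2 are only weakly biased. The target-configured ester is therefore a minor component, and its quasi-enantiomeric dioxane partner differs only relative to the remote bicycle, which makes it hard to separate. The fallback moves stereocontrol from the substrate to a reagent; it sets out from 11, comes back at 14 and makes no compound outside the list (F0). The silyl peroxide 12 is cleaved with catalytic HCl in MeOH and hydroperoxide 13 is isolated as its C6 epimer pair. It is then cyclised with a chiral bifunctional iminophosphorane–thiourea Brønsted base (10 mol%, toluene, −20 °C), so that the C3–O bond forms under catalyst control. The products from the two C6 epimers are then cis/trans ring diastereomers (3S,6R and 3S,6S) and separate on silica. This catalyst-controlled closure is an untested extension of enantioselective intramolecular oxa-Michael additions to enoates.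

**Step 8.** Ionisation at C8 beside the quaternary C9 could trigger a back-migration to an allyl-stabilised cation, or give endocyclic alkene. The fallback is a radical deoxygenation that never forms a C8 cation or the exocyclic alkene; it sets out from 16 and comes back at 18. The alcohol is acylated with methyl chlorooxoacetate (DMAP, pyridine, CH2Cl2) to the methyl oxalate F2. This is reduced with (Me3Si)3SiH and AIBN in toluene at 90 °C (Dolan–MacMillan-type deoxygenation). The C8 radical takes hydrogen on the β face, anti to the axial C9 side chain, giving the 8α-methyl group of 18 directly.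

## Further compounds

F1 | step 7 | methyl (2S)-2-[(3S,6R)-6-{2-[(1S,2R,4aS)-2-bromo-1,2,5,5-tetramethyl-1,2,3,4,4a,5,6,7-octahydronaphthalen-1-yl]ethyl}-6-methyl-1,2-dioxan-3-yl]propanoate | C[C@H](C(=O)OC)[C@@H]1CC[C@@](C)(CC[C@@]2(C)C3=CCCC(C)(C)[C@@H]3CC[C@@]2(C)Br)OO1
F2 | step 8 | methyl (2S)-2-[(3S,6R)-6-{2-[(1S,2R,4aS)-2-(2-methoxy-2-oxoacetoxy)-1,2,5,5-tetramethyl-1,2,3,4,4a,5,6,7-octahydronaphthalen-1-yl]ethyl}-6-methyl-1,2-dioxan-3-yl]propanoate | C[C@H](C(=O)OC)[C@@H]1CC[C@@](C)(CC[C@@]2(C)C3=CCCC(C)(C)[C@@H]3CC[C@@]2(C)OC(=O)C(=O)OC)OO1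
F0 | step 5 | none | none
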